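(All runs were generated by integration for substances that don't exist, and the scatter is random.)

I decide to count turnovers and leave the concentrations aside.

| setting | spring | autumn | flask |
|---|---|---|---|
| left-handed substrate | 0.63 M | 0.63 M | 0.63 M |
| right-handed substrate | 0.63 M | 0.63 M | 0.63 M |
| solid reagent | 1.1 equiv | 1.1 equiv | 1.10 equiv |
| free catalyst | 0.4 mol% | 1.6 mol% | 0.8 mol% |
| remark | run made earlier | run made earlier |  |
| time |  |  | 8.0 min |

| run | time / min | right-handed substrate / % | left-handed substrate / % | left-handed product / % |
|---|---|---|---|---|
| spring | 0.500 | 51.0 | 44.1 | 3.9 |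
| spring | 1.33 | 48.6 | 35.5 | 16.5 |
| spring | 3.00 | 48.4 | 12.8 | 39.0 |
| spring | 6.00 | 48.3 | 0.1 | 49.2 |
| autumn | 0.833 | 50.1 | 37.3 | 13.2 |
| autumn | 2.50 | 48.1 | 9.3 | 37.5 |
| autumn | 4.00 | 45.6 | 0 | 49.6 |
| autumn | 6.00 | 45.4 | 0 | 48.7 |

(each reading ± 1 percentage point)

- free catalyst is single-handed; left-handed substrate and right-handed substrate are mirror images of each other, charged as a racemate, each of them at the stated concentration
- as a solid, counted per litre of solution: solid reagent
- at the start none of the solid reagent is in solution

* whether the excess of right-handed substrate over left-handed substrate among what is left of the two reaches 95% by 8.0 min (no / yes)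
* the highest excess of right-handed substrate over left-handed substrate among what is left of the two up to 8.0 min

Between its second and third readings, the spring run reads 67.4 min⁻¹ per catalyst charged, its turnover frequency. Over its first two readings, the autumn run gives 18.2 min⁻¹. The loading rises by a factor of 4.00, but each catalyst slows by a factor of 3.70. So the two runs gain product at nearly the same pace.

For this flask I take the mean pace of the two runs and reckon:

turnovers needed = one over the loading = 125

turnovers per minute = mean pace / loading = 35.1 min⁻¹

clearing time = needed / per minute = 3.57 min

The clearing time is the turnovers needed to consume the left-handed substrate divided by the turnovers made per minute. Mine stands well inside the 8.0 min allowed. The solid reagent, at 1.10 equiv, covers the left-handed substrate.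

The forecast says yes and 99.9%, holding that “the rate is set by the solid dissolving, not by the catalyst”. My count gives a time and no excess, so it points to the yes and says nothing of that figure.

The flask answers yes, with a top excess of >99.9%.

    free catalyst → spent catalyst (k = 0.00180 s⁻¹)
    free catalyst + left-handed substrate ⇌ catalyst intermediate A (K = 10.0 L mol⁻¹, k = 120 L mol⁻¹ s⁻¹)
    partner + catalyst intermediate B → free catalyst + right-handed product (k = 1.40 L mol⁻¹ s⁻¹)
    partner + catalyst intermediate A → free catalyst + left-handed product (k = 39.0 L mol⁻¹ s⁻¹)
    solid reagent ⇌ partner, rate k5*(cs5 - [partner]) while solid is left; crystals form when [partner] > cs5 (solubility = 0.330 M, k = 0.0110 s⁻¹)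
    free catalyst + right-handed substrate ⇌ catalyst intermediate B (K = 2.00 L mol⁻¹, k = 110 L mol⁻¹ s⁻¹)

The flask reaches an excess of 95% at 3.82 min, about half of the time allowed, with right-handed substrate left at 48.3% of the two substrates charged. My clearing time falls 0.250 min earlier, and at 4.00 min the flask still holds left-handed substrate at 0.834% of the two charged. For the autumn run, the count is 62.5 turnovers at 18.2 min⁻¹, a clearing time of 3.43 min, and its left-handed substrate reads 0% at 4.00 min.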